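The carbocycle (C1 bearing the chain, C2 = CMe2, C3 = CHOH, C6 = C=CH2) is traced back to a cyclopentane. Everything rests on the hindered C1–C2 bond between the quaternary carbon and the chain-bearing methine. In the key step a 1-(1-mesyloxyalkyl)cyclopentanol that already carries the whole diene chain undergoes an aluminium-promoted semipinacol shift: the CMe2 ring carbon migrates to the exocyclic carbinol carbon. One operation enlarges the five-membered ring to the six-membered one, forms C1–C2 and sets C1 by inversion of an easily set carbinol centre. It also erases the auxiliary tertiary centre and unveils the C6 ketone for methylenation. The pyrone is attached last by Tsuji–Trost allylation.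

Key step: step 9

Remark: compounds 1, 6 and 16 are taken as commercial. TBS = tert-butyldimethylsilyl. "C10" is the last chain carbon of compounds 10–13, which becomes ring carbon C1 of the target.

Step 1
Reactants: 1 2,2-dimethylcyclopentane-1,3-dione
Product: 2 (3S)-3-hydroxy-2,2-dimethylcyclopentan-1-one
Conditions: (R)-Me-CBS oxazaborolidine (cat.), catecholborane (1 equiv), toluene, −78 °C; then H2O
Reagents that add atoms: none
Why: Corey–Bakshi–Shibata reduction, in which the (R)-catalyst reads the quaternary carbon as the large and the ring CH2 as the small group and delivers hydride to the face that gives the S carbinol (later C3), while one equivalent of the mild borane at low temperature should stop at the hydroxy ketone.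

Step 2
Reactants: 2 (3S)-3-hydroxy-2,2-dimethylcyclopentan-1-one
Product: 3 (3S)-3-(TBSO)-2,2-dimethylcyclopentan-1-one
Conditions: TBSCl, imidazole, DMF, 40 °C
Reagents that add atoms: tert-butyldimethylsilyl chloride, CC(C)(C)[Si](C)(C)Cl
Why: Standard silylation, which blocks retro-aldol cleavage of the β-hydroxy ketone in the basic steps that follow and shields one ring face.

Step 3
Reactants: 3 (3S)-3-(TBSO)-2,2-dimethylcyclopentan-1-one
Product: 5 1-[(1R,3S)-3-(TBSO)-1-hydroxy-2,2-dimethylcyclopentyl]ethan-1-one, via enol ether carbinol 4 (not isolated)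
Conditions: ethyl vinyl ether, t-BuLi, THF, −78 to 0 °C; then 3, −78 °C; then 0.5 M HCl, THF, 0 °C
Reagents that add atoms: ethyl vinyl ether, C=COCC; water, O
Why: 1,2-addition of an acyl anion equivalent (α-lithiated enol ether), a small sp2 nucleophile of the kind that adds to neopentyl cyclopentanones such as 17-oxo steroids; it should approach anti to the silyloxy group to give the 1R carbinol (a minor epimer would be removed by chromatography), and dilute acid hydrolyses the enol ether of 4 faster than it touches the TBS ether.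

Step 4
Reactants: 6 geranyl acetate
Product: 7 (2E,6E)-8-hydroxy-3,7-dimethylocta-2,6-dien-1-yl acetate
Conditions: SeO2 (cat.), t-BuOOH, salicylic acid (cat.), CH2Cl2, rt
Reagents that add atoms: tert-butyl hydroperoxide, CC(C)(C)OO
Why: Selenium dioxide allylic oxidation (ene reaction, then [2,3]-shift) attacks the electron-richer terminal alkene at its E-methyl group, because the 2,3-alkene is deactivated by the acetoxy group.

Step 5
Reactants: 7 (2E,6E)-8-hydroxy-3,7-dimethylocta-2,6-dien-1-yl acetate
Product: 8 (2E,6E)-8-bromo-3,7-dimethylocta-2,6-dien-1-yl acetate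
Conditions: CBr4, PPh3, CH2Cl2, 0 °C
Reagents that add atoms: carbon tetrabromide, BrC(Br)(Br)Br
Why: Appel bromination converts the primary allylic alcohol by SN2 under neutral conditions, without allylic transposition or loss of alkene geometry.

Step 6
Reactants: 5 1-[(1R,3S)-3-(TBSO)-1-hydroxy-2,2-dimethylcyclopentyl]ethan-1-one; 8 (2E,6E)-8-bromo-3,7-dimethylocta-2,6-dien-1-yl acetate
Product: 10 (2E,6E)-10-[(1R,3S)-3-(TBSO)-1-hydroxy-2,2-dimethylcyclopentyl]-3,7-dimethyl-10-oxodeca-2,6-dien-1-yl acetate, via dilithium alkoxide enolate 9 (not isolated)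
Conditions: LDA (2.2 equiv), THF, −78 °C; then 8, −78 to −30 °C; then H2O
Reagents that add atoms: none
Why: Enolate alkylation of a ketone with a single enolisable position (the methyl group), in which the enolate carbon of 9 should displace the primary allylic bromide by SN2 at low temperature faster than it attacks the acetate and faster than the hindered tertiary alkoxide is O-alkylated.

Step 7
Reactants: 10 (2E,6E)-10-[(1R,3S)-3-(TBSO)-1-hydroxy-2,2-dimethylcyclopentyl]-3,7-dimethyl-10-oxodeca-2,6-dien-1-yl acetate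
Product: 11 (2E,6E,10S)-10-hydroxy-10-[(1R,3S)-3-(TBSO)-1-hydroxy-2,2-dimethylcyclopentyl]-3,7-dimethyldeca-2,6-dien-1-yl acetate
Conditions: Zn(BH4)2, Et2O, −20 °C; aq. NH4Cl
Reagents that add atoms: none
Why: Chelation-controlled (Cram chelate) reduction of an α-hydroxy ketone, in which zinc ties the two oxygens together and hydride arrives from the side of the ring CH2, away from the CMe2 group; this sets 10S, and the ester, silyl ether and alkenes are inert to zinc borohydride.

Step 8
Reactants: 11 (2E,6E,10S)-10-hydroxy-10-[(1R,3S)-3-(TBSO)-1-hydroxy-2,2-dimethylcyclopentyl]-3,7-dimethyldeca-2,6-dien-1-yl acetate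
Product: 12 (2E,6E,10S)-10-[(1R,3S)-3-(TBSO)-1-hydroxy-2,2-dimethylcyclopentyl]-10-(methanesulfonyloxy)-3,7-dimethyldeca-2,6-dien-1-yl acetate
Conditions: MsCl, Et3N, CH2Cl2, −20 to 0 °C
Reagents that add atoms: methanesulfonyl chloride, CS(=O)(=O)Cl
Why: Sulfonylation via sulfene is fast at the secondary hydroxyl, whereas the tertiary hydroxyl next to a quaternary carbon should not react at this temperature.

Step 9
Reactants: 12 (2E,6E,10S)-10-[(1R,3S)-3-(TBSO)-1-hydroxy-2,2-dimethylcyclopentyl]-10-(methanesulfonyloxy)-3,7-dimethyldeca-2,6-dien-1-yl acetate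
Product: 14 (2E,6E)-9-[(1S,3S)-3-(TBSO)-2,2-dimethyl-6-oxocyclohexyl]-3,7-dimethylnona-2,6-dien-1-yl acetate, via chloro(ethyl)aluminium alkoxide 13 (not isolated)
Conditions: Et2AlCl (2.5 equiv), CH2Cl2, −78 to −30 °C; cold 1 M HCl
Reagents that add atoms: none
Why: Et2AlCl turns the tertiary alcohol into aluminium alkoxide 13 and binds the mesylate, so the alkoxide pushes while the sulfonate is pulled off and the ring bond from the carbinol carbon to the CMe2 carbon shifts to C10 in one concerted event; this is the organoaluminium-promoted pinacol-type (semipinacol) rearrangement of 2-sulfonyloxy alcohols, the same type as the D-homoannulation of 17-hydroxy-20-sulfonyloxy steroids. No ring is closed by cyclisation: the six-membered ring arises by one-carbon enlargement of the cyclopentane, with C10 inserted between the former carbinol carbon (now the ketone, later C6) and the CMe2 carbon. The one new ring stereocentre (former C10, later C1) is set by the antiperiplanar, invertive 1,2-shift, so the 10S mesylate gives the S-configured α-carbon cis to the silyloxy group, while the tertiary relay centre is erased. The step needs migration of the quaternary carbon rather than the ring CH2, and rearrangement rather than epoxide closure. A tert-alkyl group is the better migrating group, and of the two rotamers that hold O–Al and OMs gauche, as chelation demands, the (1R,10S) isomer prefers the one with the CMe2 bond anti to the mesylate, because it keeps the chain out of the cleft between the two ring carbons; the same chelation denies the anti O/OMs arrangement that an epoxide would need. Low temperature and the proton-scavenging alkylaluminium should spare the trisubstituted alkenes, the allylic acetate and the new α-stereocentre.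

Step 10
Reactants: 14 (2E,6E)-9-[(1S,3S)-3-(TBSO)-2,2-dimethyl-6-oxocyclohexyl]-3,7-dimethylnona-2,6-dien-1-yl acetate
Product: 15 (2E,6E)-9-[(1R,3S)-3-(TBSO)-2,2-dimethyl-6-methylidenecyclohexyl]-3,7-dimethylnona-2,6-dien-1-yl acetate
Conditions: Zn, CH2Br2, TiCl4, THF; then 14, CH2Cl2, 0 °C to rt
Reagents that add atoms: dibromomethane, BrCBr
Why: Lombardo methylenation uses a non-basic zinc–titanium gem-dimetallic reagent that methylenates hindered, enolisable ketones without epimerising the α-carbon and leaves esters, silyl ethers and alkenes alone (the descriptor changes from S to R only through the priority rules).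

Step 11
Reactants: 15 (2E,6E)-9-[(1R,3S)-3-(TBSO)-2,2-dimethyl-6-methylidenecyclohexyl]-3,7-dimethylnona-2,6-dien-1-yl acetate; 16 4-hydroxy-6-methyl-2H-pyran-2-one
Product: 17 3-{(2E,6E)-9-[(1R,3S)-3-(TBSO)-2,2-dimethyl-6-methylidenecyclohexyl]-3,7-dimethylnona-2,6-dien-1-yl}-4-hydroxy-6-methyl-2H-pyran-2-one
Conditions: Pd(PPh3)4 (cat.), DBU, THF, 50 °C
Reagents that add atoms: none
Why: Tsuji–Trost allylation of a highly acidic, soft nucleophile that is allylated at C3 under palladium(0); any O-allyl ether is re-ionised and funnelled to the C-allyl product, and attack at the unsubstituted allyl terminus keeps the linear E-alkene.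

Step 12
Reactants: 17 3-{(2E,6E)-9-[(1R,3S)-3-(TBSO)-2,2-dimethyl-6-methylidenecyclohexyl]-3,7-dimethylnona-2,6-dien-1-yl}-4-hydroxy-6-methyl-2H-pyran-2-one
Product: 18 sartorypyrone D
Conditions: HF·pyridine, pyridine, THF, 0 °C to rt
Reagents that add atoms: none
Why: Fluoride-driven desilylation under buffered conditions that should be mild enough for the exocyclic methylene group, the trisubstituted alkenes and the pyrone, and that touches no stereocentre.

Compound list
1 | 2,2-dimethylcyclopentane-1,3-dione | CC1(C)C(=O)CCC1=O | starting material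
2 | (3S)-3-hydroxy-2,2-dimethylcyclopentan-1-one | O=C1CC[C@H](O)C1(C)C | intermediate
3 | (3S)-3-(tert-butyldimethylsilyloxy)-2,2-dimethylcyclopentan-1-one | O=C1CC[C@H](O[Si](C)(C)C(C)(C)C)C1(C)C | intermediate
4 | (1R,3S)-3-(TBSO)-1-(1-ethoxyethenyl)-2,2-dimethylcyclopentan-1-ol (not isolated) | C=C(OCC)[C@@]1(O)CC[C@H](O[Si](C)(C)C(C)(C)C)C1(C)C | intermediate
5 | 1-[(1R,3S)-3-(TBSO)-1-hydroxy-2,2-dimethylcyclopentyl]ethan-1-one | CC(=O)[C@@]1(O)CC[C@H](O[Si](C)(C)C(C)(C)C)C1(C)C | intermediate
6 | geranyl acetate, (2E)-3,7-dimethylocta-2,6-dien-1-yl acetate | CC(C)=CCC/C(C)=C/COC(C)=O | starting material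
7 | (2E,6E)-8-hydroxy-3,7-dimethylocta-2,6-dien-1-yl acetate | OC/C(C)=C/CC/C(C)=C/COC(C)=O | intermediate
8 | (2E,6E)-8-bromo-3,7-dimethylocta-2,6-dien-1-yl acetate | BrC/C(C)=C/CC/C(C)=C/COC(C)=O | intermediate
9 | dilithium alkoxide enolate of 5 (not isolated) | C=C(O[Li])[C@@]1(O[Li])CC[C@H](O[Si](C)(C)C(C)(C)C)C1(C)C | intermediate
10 | (2E,6E)-10-[(1R,3S)-3-(TBSO)-1-hydroxy-2,2-dimethylcyclopentyl]-3,7-dimethyl-10-oxodeca-2,6-dien-1-yl acetate | O=C(CC/C(C)=C/CC/C(C)=C/COC(C)=O)[C@@]1(O)CC[C@H](O[Si](C)(C)C(C)(C)C)C1(C)C | intermediate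
11 | (2E,6E,10S)-10-hydroxy-10-[(1R,3S)-3-(TBSO)-1-hydroxy-2,2-dimethylcyclopentyl]-3,7-dimethyldeca-2,6-dien-1-yl acetate | O[C@@H](CC/C(C)=C/CC/C(C)=C/COC(C)=O)[C@@]1(O)CC[C@H](O[Si](C)(C)C(C)(C)C)C1(C)C | intermediate
12 | (2E,6E,10S)-10-[(1R,3S)-3-(TBSO)-1-hydroxy-2,2-dimethylcyclopentyl]-10-(methanesulfonyloxy)-3,7-dimethyldeca-2,6-dien-1-yl acetate | CS(=O)(=O)O[C@@H](CC/C(C)=C/CC/C(C)=C/COC(C)=O)[C@@]1(O)CC[C@H](O[Si](C)(C)C(C)(C)C)C1(C)C | intermediate
13 | chloro(ethyl)aluminium alkoxide of 12 (not isolated) | CS(=O)(=O)O[C@@H](CC/C(C)=C/CC/C(C)=C/COC(C)=O)[C@@]1(O[Al](Cl)CC)CC[C@H](O[Si](C)(C)C(C)(C)C)C1(C)C | intermediate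
14 | (2E,6E)-9-[(1S,3S)-3-(TBSO)-2,2-dimethyl-6-oxocyclohexyl]-3,7-dimethylnona-2,6-dien-1-yl acetate | O=C1CC[C@H](O[Si](C)(C)C(C)(C)C)C(C)(C)[C@@H]1CC/C(C)=C/CC/C(C)=C/COC(C)=O | intermediate
15 | (2E,6E)-9-[(1R,3S)-3-(TBSO)-2,2-dimethyl-6-methylidenecyclohexyl]-3,7-dimethylnona-2,6-dien-1-yl acetate | C=C1CC[C@H](O[Si](C)(C)C(C)(C)C)C(C)(C)[C@@H]1CC/C(C)=C/CC/C(C)=C/COC(C)=O | intermediate
16 | 4-hydroxy-6-methyl-2H-pyran-2-one (triacetic acid lactone) | Cc1cc(O)cc(=O)o1 | starting material
17 | 3-{(2E,6E)-9-[(1R,3S)-3-(TBSO)-2,2-dimethyl-6-methylidenecyclohexyl]-3,7-dimethylnona-2,6-dien-1-yl}-4-hydroxy-6-methyl-2H-pyran-2-one | C=C1CC[C@H](O[Si](C)(C)C(C)(C)C)C(C)(C)[C@@H]1CC/C(C)=C/CC/C(C)=C/Cc1c(O)cc(C)oc1=O | intermediate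
18 | sartorypyrone D, 4-hydroxy-3-{(2E,6E)-9-[(1R,3S)-3-hydroxy-2,2-dimethyl-6-methylidenecyclohexyl]-3,7-dimethylnona-2,6-dien-1-yl}-6-methyl-2H-pyran-2-one | C=C1CC[C@H](O)C(C)(C)[C@@H]1CC/C(C)=C/CC/C(C)=C/Cc1c(O)cc(C)oc1=O | target

Total step count: 12. Longest linear sequence: 10 (steps 1–3 and 6–12).

Steps most likely to fail

Step 9. The shift of the quaternary carbon competes with the shift of the ring CH2 and with closure of the alkoxide onto C10. The Lewis acid may also trigger attack of the nearest trisubstituted alkene on the activated carbonyl. The fallback sets out from 12 and comes back at 14, and it makes the competing closure part of the route.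
- Sodium hydride in THF closes 12, with inversion at C10, to the spiro-epoxide (2E,6E)-9-[(2R,3R,5S)-5-(TBSO)-4,4-dimethyl-1-oxaspiro[2.4]heptan-2-yl]-3,7-dimethylnona-2,6-dien-1-yl acetate F1.
- Magnesium bromide etherate opens F1 at the secondary carbon, with a second inversion, to the bromomagnesium alkoxide of the (10S)-bromohydrin F2.
- On warming in toluene, F2 undergoes the ring enlargement known for magnesium salts of 1-(1-haloalkyl)cycloalkanols.
- Three inversions in all lead to the same configuration as the direct shift.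

Step 11. O-allylation may fail to revert, the nucleophile may attack the substituted allyl terminus, and syn–anti exchange in the allyl unit may erode the E geometry. The fallback sets out from 15 and comes back at 17, and it builds the pyrone on the chain instead of alkylating it.
- Palladium-catalysed allylation of the sodium enolate of methyl acetoacetate, a carbon nucleophile with no O/C ambiguity, gives the methyl 2-acetyl-alkadienoate F3.
- Its dianion (NaH, then n-BuLi) is acylated at the terminal carbon by N-methoxy-N-methylacetamide to the methyl 2-allyl-3,5-dioxohexanoate F4.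
- DBU in refluxing toluene lactonises F4 to 17.

Step 10. The bulky titanium reagent may add only slowly to the flanked carbonyl, and enolisation may cost the configuration at the α-carbon. The fallback sets out from 14 and comes back at 15, and it separates addition from elimination (Peterson olefination).
- Excess (trimethylsilyl)methyllithium on cerium(III) chloride, a small and weakly basic nucleophile, adds to the ketone and also consumes the acetate. This gives the β-hydroxysilane allylic alcohol F5 (either epimer at the new carbinol carbon).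
- Potassium hydride effects the elimination, which can only give the exocyclic alkene, to the allylic alcohol F6.
- Acetic anhydride and pyridine restore 15.

Further compounds
F1 | step 9 | (2E,6E)-9-[(2R,3R,5S)-5-(TBSO)-4,4-dimethyl-1-oxaspiro[2.4]heptan-2-yl]-3,7-dimethylnona-2,6-dien-1-yl acetate | O1[C@H](CC/C(C)=C/CC/C(C)=C/COC(C)=O)[C@]12CC[C@H](O[Si](C)(C)C(C)(C)C)C2(C)C
F2 | step 9 | bromomagnesium alkoxide of (2E,6E,10S)-10-bromo-10-[(1R,3S)-3-(TBSO)-1-hydroxy-2,2-dimethylcyclopentyl]-3,7-dimethyldeca-2,6-dien-1-yl acetate | Br[C@@H](CC/C(C)=C/CC/C(C)=C/COC(C)=O)[C@@]1(O[Mg]Br)CC[C@H](O[Si](C)(C)C(C)(C)C)C1(C)C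
F3 | step 11 | methyl (4E,8E)-2-acetyl-11-[(1R,3S)-3-(TBSO)-2,2-dimethyl-6-methylidenecyclohexyl]-5,9-dimethylundeca-4,8-dienoate (C2 epimerisable) | C=C1CC[C@H](O[Si](C)(C)C(C)(C)C)C(C)(C)[C@@H]1CC/C(C)=C/CC/C(C)=C/CC(C(C)=O)C(=O)OC
F4 | step 11 | methyl 2-{(2E,6E)-9-[(1R,3S)-3-(TBSO)-2,2-dimethyl-6-methylidenecyclohexyl]-3,7-dimethylnona-2,6-dien-1-yl}-3,5-dioxohexanoate (C2 epimerisable) | C=C1CC[C@H](O[Si](C)(C)C(C)(C)C)C(C)(C)[C@@H]1CC/C(C)=C/CC/C(C)=C/CC(C(=O)CC(C)=O)C(=O)OC
F5 | step 10 | (2S,4S)-4-(TBSO)-2-[(3E,7E)-9-hydroxy-3,7-dimethylnona-3,7-dien-1-yl]-3,3-dimethyl-1-[(trimethylsilyl)methyl]cyclohexan-1-ol (either C1 epimer) | C[Si](C)(C)CC1(O)CC[C@H](O[Si](C)(C)C(C)(C)C)C(C)(C)[C@@H]1CC/C(C)=C/CC/C(C)=C/CO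
F6 | step 10 | (2E,6E)-9-[(1R,3S)-3-(TBSO)-2,2-dimethyl-6-methylidenecyclohexyl]-3,7-dimethylnona-2,6-dien-1-ol | C=C1CC[C@H](O[Si](C)(C)C(C)(C)C)C(C)(C)[C@@H]1CC/C(C)=C/CC/C(C)=C/CO
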